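All runs are calculated for substances that don't exist; scatter was added.

It is easy to take a charge of E for E on hand, and then gamma's 2.50 equiv looks ready to carry J to D, two E to each D; yet blue, with 2.2 equiv, shows D at 43% in its last reading, with J still at 12%.

common to all: J 0.050 M

|  | E | remark | time |
|---|---|---|---|
| ochre | 0.32 equiv | run made earlier |  |
| blue | 2.2 equiv | run made earlier |  |
| beta | 0.500 equiv |  | 5.0 d |
| gamma | 2.50 equiv |  | 5.0 d |

- ochre (time / d: D / %, Z / %, J / %): 0.625: 0, 9, 65; 1.25: 0, 9, 55; 1.67: 1, 9, 47; 2.50: 0, 9, 38; 3.00: 0, 10, 38; 4.00: 5, 10, 28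
- blue (time / d: D / %, Z / %, J / %): 0.625: 22, 28, 37; 1.25: 30, 28, 27; 1.67: 29, 25, 21; 2.50: 32, 26, 18; 3.00: 33, 23, 17; 4.00: 43, 24, 12

(readings scatter by 2 percentage points)

1. which of these holds the largest part of the J at the end of beta (J / G / Z / D)
2. which of these holds the largest part of the J at the end of gamma (J / G / Z / D)
3. final D in gamma, as a percentage of the J charged

- percentages count the J that a species holds: one L counts as two
- Z is meant together with its X
- solid, in amounts per volume of the solution: X
- the numbers in the tables scatter by 2 percentage points (one standard deviation)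
- steps under discussion: E <-> Q; X <-> Z; J + E -> Z; E + Z -> D; J + E -> G; 2 J -> L; E + G -> D

So I follow the spent share: the fraction of the charged E that sits in adducts, counting Z once and D as two (G is not read). By the first reading it has jumped: at 0.625 d blue reads 0.327 and ochre 0.281, alike within the scatter, and I take Q, its resting state, to hold the E that is neither free nor in an adduct. In the middle the share creeps, and blue reads 0.400 at 1.25 d and 0.500 at 4.00 d. Carried on at that pace, the spent share at 5.0 d is 0.536, an estimate from blue that I apply to gamma and beta.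

In gamma that makes Z plus two D come to 1.34 as a fraction of the J charged, so with Z at blue's 24% my D is 55.0%, above that Z and blue's last J, with G unread and so unranked. In beta I let J follow a line in one over J drawn from the charge through ochre's last reading, which I read as the pairing of two J into L, and my J reaches 23.7%; split as in ochre's last reading, the share gives Z 13.4% and D 6.70%, so my J stands above my Z and D, with G again unranked.

The forecast, lower than my D, says J for beta, D for gamma and 48%, holding that “E is parked as Q and released slowly”.

The flask gives J in beta at 22.1%, and D in gamma at 50.4%.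

    E ⇌ Q (K = 19.0, k = 7.80 × 10⁻⁵ s⁻¹)
    X ⇌ Z, rate k2*(cs2 - [Z]) while solid is left; crystals form when [Z] > cs2 (solubility = 17.0 mM, k = 2.00 × 10⁻⁴ s⁻¹)
    J + E → Z (k = 5.40 × 10⁻⁴ M⁻¹ s⁻¹)
    E + Z → D (k = 5.40 × 10⁻⁴ M⁻¹ s⁻¹)
    J + E → G (k = 2.90 × 10⁻⁴ M⁻¹ s⁻¹)
    2 J → L (k = 6.50 × 10⁻⁵ M⁻¹ s⁻¹)
    E + G → D (k = 0.00160 M⁻¹ s⁻¹)

Gamma's spent share comes to 0.493, below my 0.536. With E and Q unconnected, gamma's D is 96.2% against 50.4%, and left ten times as long it is 83.5%, the turning of E into Q having a net turnover of 1.18 equiv by the reading. The neighbour of gamma charged with 1.00 equiv has Z at 19.9%, so that share gives it D of 14.7%, and it holds 14.4%.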